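The target is a pseudo-meso 2,4-dimethylpentan-3-one whose C2 and C4 carry two nearly identical 4-pyranone rings (ring A pentyl, ring B ethyl). The route rests on disconnecting the pyran-2-yl carbon of ring A (C2A) from methine C2. Because C2 lies alpha to the C3 ketone, it can be passed through a planar alpha-keto radical. A nickel/pybox-catalysed stereoconvergent Negishi coupling unites the ring A zinc reagent with a C2-epimeric alpha-bromoketone that already carries ring B and (4S). One operation forms the bond, sets (2R) by ligand control and gives the target at its final oxidation level, without base. The mirror-image ligand makes the bromoketone from 2,4-dibromopentan-3-one.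

Key step: step 7

The pybox antipode that gives the (S)-centre in step 4 is to be identified from the configuration of 10. C2 and C4 are locally mirror images (same priority order C=O > pyranonyl > CH3 > H), so step 7 then uses the mirror-image ligand.

Step 1
Reactants: 1 propanoyl chloride; 2 1,1-dichloroprop-1-ene
Product: 4 1,1-dichloro-2-methylpent-1-en-3-one, via trichloroketone adduct 3 (not isolated)
Conditions: AlCl3 (1.1 equiv), CH2Cl2, 0 °C to rt; crude 3, Et3N (1.1 equiv), Et2O, 0 °C
Reagents that add atoms: none
Why: Friedel–Crafts-type acylation of a chloroalkene, in which the acylium ion attacks the CH carbon of 2 (the cation is then stabilised by both chlorines), chloride capture gives 3, and E1cB loss of HCl gives the conjugated dichlorovinyl ketone with no stereocentre left.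

Step 2
Reactants: 4 1,1-dichloro-2-methylpent-1-en-3-one; 1 propanoyl chloride
Product: 6 2-chloro-6-ethyl-3,5-dimethyl-4H-pyran-4-one, via dichlorovinyl diketone 5 (not isolated)
Conditions: MgBr2·OEt2 (2.5 equiv), iPr2NEt (3 equiv), CH2Cl2, rt, then 40 °C
Reagents that add atoms: none
Why: Magnesium-mediated soft enolisation at the only enolisable methylene of 4 and Claisen-type C-acylation give 5, whose enol oxygen closes the 4-pyranone by 6-endo conjugate addition to the dichlorovinyl carbon and loss of chloride (pyranone synthesis by acylation and cyclisation of an enone with a beta leaving group).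

Step 3
Reactants: 6 2-chloro-6-ethyl-3,5-dimethyl-4H-pyran-4-one
Product: 7 2-ethyl-6-iodo-3,5-dimethyl-4H-pyran-4-one
Conditions: NaI (5 equiv), Me3SiCl (10 mol %), MeCN, 60 °C, dark
Reagents that add atoms: sodium iodide, [Na+].[I-]
Why: Finkelstein-type halogen exchange by addition–elimination at the vinylogous acid chloride carbon, driven by precipitation of NaCl, should give the iodide needed for mild zinc insertion.

Step 4
Reactants: 7 2-ethyl-6-iodo-3,5-dimethyl-4H-pyran-4-one; 8 2,4-dibromopentan-3-one (commercial dl/meso mixture)
Product: 10 (4S)-2-bromo-4-(6-ethyl-3,5-dimethyl-4-oxo-4H-pyran-2-yl)pentan-3-one (both C2 epimers), via ring B pyranonylzinc iodide 9 (not isolated)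
Conditions: (a) Zn dust (1.5 equiv), LiCl (1.5 equiv), THF, 25 °C; (b) 8 (3 equiv), NiCl2(dme) (10 mol %), Ph-pybox (13 mol %, the antipode that gives the (S)-centre of 10), DME/THF, −30 °C; pH 7 buffer, neutral silica
Reagents that add atoms: none
Why: Stereoconvergent nickel/pybox-catalysed Negishi arylation of a racemic secondary alpha-bromoketone, in which monovalent nickel abstracts one bromine, the planar alpha-keto radical is captured by the chiral pyranonyl–nickel complex, reductive elimination sets the (S)-centre under ligand control without base, and the threefold excess of 8 should keep the second C–Br bond intact.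

Step 5
Reactants: 4 1,1-dichloro-2-methylpent-1-en-3-one; 11 hexanoyl chloride
Product: 13 2-chloro-3,5-dimethyl-6-pentyl-4H-pyran-4-one, via dichlorovinyl diketone 12 (not isolated)
Conditions: MgBr2·OEt2 (2.5 equiv), iPr2NEt (3 equiv), CH2Cl2, rt, then 40 °C
Reagents that add atoms: none
Why: The same soft-enolisation Claisen-type C-acylation and 6-endo addition–elimination ring closure as in step 2, now with the hexanoyl unit that supplies the pentyl-bearing carbon of ring A.

Step 6
Reactants: 13 2-chloro-3,5-dimethyl-6-pentyl-4H-pyran-4-one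
Product: 14 2-iodo-3,5-dimethyl-6-pentyl-4H-pyran-4-one
Conditions: NaI (5 equiv), Me3SiCl (10 mol %), MeCN, 60 °C, dark
Reagents that add atoms: sodium iodide, [Na+].[I-]
Why: Finkelstein-type addition–elimination halogen exchange as in step 3, driven by precipitation of NaCl.

Step 7
Reactants: 14 2-iodo-3,5-dimethyl-6-pentyl-4H-pyran-4-one; 10 (4S)-2-bromo-4-(6-ethyl-3,5-dimethyl-4-oxo-4H-pyran-2-yl)pentan-3-one (both C2 epimers)
Product: 16 (2R,4S)-2-(3,5-dimethyl-4-oxo-6-pentyl-4H-pyran-2-yl)-4-(6-ethyl-3,5-dimethyl-4-oxo-4H-pyran-2-yl)pentan-3-one (target), via ring A pyranonylzinc iodide 15 (not isolated)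
Conditions: (a) 14 (1.5 equiv), Zn dust, LiCl, THF, 25 °C; (b) 10 (1 equiv), NiCl2(dme) (10 mol %), Ph-pybox (13 mol %, enantiomer chosen for the (2R) configuration of 16), DME/THF, −30 °C; pH 7 buffer at −30 °C, neutral silica
Reagents that add atoms: none
Why: Zinc inserts into the C–I bond of 14 to give 15; monovalent nickel abstracts bromine from either C2 epimer of 10, the planar alpha-keto radical at C2 (conjugated with the C3 carbonyl) is captured by the chiral pyranonyl–nickel complex, and reductive elimination from trivalent nickel forms the C2A–C2 bond. The closest known reaction type is the nickel/pybox-catalysed stereoconvergent Negishi arylation of racemic secondary alpha-bromoketones with arylzinc halides, which gives tertiary alpha-aryl ketones without racemisation. No ring is closed. The new centre C2 should be set as (R) by the mirror image of the step 4 ligand and not by the lost C–Br configuration, while C4 stays untouched because the medium holds no base stronger than the organozinc and is kept at −30 °C. The step needs chemoselectivity for C–Br over the ketone and both pyranone carbonyls, which the low nucleophilicity of 15 secures, and it needs ligand control to override the bias of C4. Errors of either coupling end mainly in the separable (2S,4S) and (2R,4R) diastereomers, so the two ligand-controlled events should statistically raise the enantiopurity of 16.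

Compound list
1 | propanoyl chloride | CCC(=O)Cl | starting material
2 | 1,1-dichloroprop-1-ene | CC=C(Cl)Cl | starting material
3 | 1,1,1-trichloro-2-methylpentan-3-one (racemic) | CCC(=O)C(C)C(Cl)(Cl)Cl | intermediate
4 | 1,1-dichloro-2-methylpent-1-en-3-one | CCC(=O)C(C)=C(Cl)Cl | intermediate
5 | 1,1-dichloro-2,4-dimethylhept-1-ene-3,5-dione (racemic) | CCC(=O)C(C)C(=O)C(C)=C(Cl)Cl | intermediate
6 | 2-chloro-6-ethyl-3,5-dimethyl-4H-pyran-4-one | CCc1oc(Cl)c(C)c(=O)c1C | intermediate
7 | 2-ethyl-6-iodo-3,5-dimethyl-4H-pyran-4-one | CCc1oc(I)c(C)c(=O)c1C | intermediate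
8 | 2,4-dibromopentan-3-one (dl/meso mixture) | CC(Br)C(=O)C(C)Br | starting material
9 | (6-ethyl-3,5-dimethyl-4-oxo-4H-pyran-2-yl)zinc iodide | CCc1oc([Zn]I)c(C)c(=O)c1C | intermediate
10 | (4S)-2-bromo-4-(6-ethyl-3,5-dimethyl-4-oxo-4H-pyran-2-yl)pentan-3-one, both C2 epimers | CC(Br)C(=O)[C@@H](C)c1oc(CC)c(C)c(=O)c1C | intermediate
11 | hexanoyl chloride | CCCCCC(=O)Cl | starting material
12 | 1,1-dichloro-2,4-dimethyldec-1-ene-3,5-dione (racemic) | CCCCCC(=O)C(C)C(=O)C(C)=C(Cl)Cl | intermediate
13 | 2-chloro-3,5-dimethyl-6-pentyl-4H-pyran-4-one | CCCCCc1oc(Cl)c(C)c(=O)c1C | intermediate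
14 | 2-iodo-3,5-dimethyl-6-pentyl-4H-pyran-4-one | CCCCCc1oc(I)c(C)c(=O)c1C | intermediate
15 | (3,5-dimethyl-4-oxo-6-pentyl-4H-pyran-2-yl)zinc iodide | CCCCCc1oc([Zn]I)c(C)c(=O)c1C | intermediate
16 | (2R,4S)-2-(3,5-dimethyl-4-oxo-6-pentyl-4H-pyran-2-yl)-4-(6-ethyl-3,5-dimethyl-4-oxo-4H-pyran-2-yl)pentan-3-one | CCCCCc1oc([C@@H](C)C(=O)[C@@H](C)c2oc(CC)c(C)c(=O)c2C)c(C)c(=O)c1C | target

Total step count: 7. Longest linear sequence: 5 (steps 1, 2, 3, 4, 7).

Steps most likely to fail

Step 7. Transmetalation of the hindered, electron-poor zinc reagent may be slow. The neighbouring C4 centre may erode ligand control. C2 and C4 may epimerise by enolisation during the reaction or work-up. The fallback inverts the polarity, sets out from 10 and 14, and comes back at 16. Zinc dust in THF converts 10 into its Reformatsky reagent, the bromozinc enolate F1. F1 is coupled with 14 under Pd(dba)2/Q-phos catalysis in THF at rt, a neutral alpha-arylation of a zinc enolate. C2 then forms without control, and 16 is separated by chromatography from the (2S,4S)-epimer F2. The preset C4 centre still secures the absolute configuration.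

Step 4. Both bromides may be lost reductively through an oxyallyl-type pathway, and a second arylation of the product may occur. The fallback changes the linchpin to one with two halides of different reactivity, sets out from 7 (through 9), and comes back at 10. Commercial 2-chloropentan-3-one is brominated (Br2, cat. HBr, CH2Cl2) at its free alpha'-methylene to 2-bromo-4-chloropentan-3-one F3. The nickel catalyst of step 4 should engage only the C–Br bond of F3 and give (4S)-2-chloro-4-(6-ethyl-3,5-dimethyl-4-oxo-4H-pyran-2-yl)pentan-3-one F4. Halide exchange with excess LiBr in acetone then gives 10.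

Step 5. The amine or halide may attack the dichlorovinyl terminus, and O-acylation may compete with C-acylation. The fallback replaces the chlorides by base-tolerant sulfur leaving groups, sets out from 11, and comes back at 13. Pentan-3-one, NaH, CS2 and MeI give the ketene dithioacetal 2-methyl-1,1-bis(methylsulfanyl)pent-1-en-3-one F5. Its kinetic lithium enolate (LDA, THF, −78 °C) is C-acylated with 11 to 2,4-dimethyl-1,1-bis(methylsulfanyl)dec-1-ene-3,5-dione F6. TFA closes the ring with loss of methanethiol to 3,5-dimethyl-2-(methylsulfanyl)-6-pentyl-4H-pyran-4-one F7. Chlorinolysis with SO2Cl2 (CH2Cl2, 0 °C) exchanges the methylsulfanyl group for chloride and gives 13.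

Further compounds
F1 | step 7 | bromozinc enolate of 10, bromo{[(4S)-4-(6-ethyl-3,5-dimethyl-4-oxo-4H-pyran-2-yl)pent-2-en-3-yl]oxy}zinc | CC=C(O[Zn]Br)[C@@H](C)c1oc(CC)c(C)c(=O)c1C
F2 | step 7 | (2S,4S)-2-(3,5-dimethyl-4-oxo-6-pentyl-4H-pyran-2-yl)-4-(6-ethyl-3,5-dimethyl-4-oxo-4H-pyran-2-yl)pentan-3-one | CCCCCc1oc([C@H](C)C(=O)[C@@H](C)c2oc(CC)c(C)c(=O)c2C)c(C)c(=O)c1C
F3 | step 4 | 2-bromo-4-chloropentan-3-one (stereoisomer mixture) | CC(Br)C(=O)C(C)Cl
F4 | step 4 | (4S)-2-chloro-4-(6-ethyl-3,5-dimethyl-4-oxo-4H-pyran-2-yl)pentan-3-one, both C2 epimers | CC(Cl)C(=O)[C@@H](C)c1oc(CC)c(C)c(=O)c1C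
F5 | step 5 | 2-methyl-1,1-bis(methylsulfanyl)pent-1-en-3-one | CCC(=O)C(C)=C(SC)SC
F6 | step 5 | 2,4-dimethyl-1,1-bis(methylsulfanyl)dec-1-ene-3,5-dione (racemic) | CCCCCC(=O)C(C)C(=O)C(C)=C(SC)SC
F7 | step 5 | 3,5-dimethyl-2-(methylsulfanyl)-6-pentyl-4H-pyran-4-one | CCCCCc1oc(SC)c(C)c(=O)c1C
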